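Everything rests on cutting, at each of the two quaternary carbons, the bond to the homogeranyl CH2 and the bond to the vinyl group. The key step exploits that both carbons, C(aryl)(CH3)(CH=CH2)(CH2R), are benzylic and methyl-bearing and sit on different rings of the diaryl ether: para to the middle oxygen of trioxygenated ring A (R) and ortho to the hydroxyl of ring B (S). Each can therefore be read out from an ArCH(CH3)O carbinol. One double lithiation–borylation of the bis(N,N-diisopropylcarbamate) of the diaryl ether (R,S)-diol with two homogeranyl pinacol boronates attaches both chains and fixes both centres as tertiary boronates; double Zweifel vinylation and MOM removal follow.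

Key step: step 12

Remark: 1, 6 and 13 are taken as purchasable; boron ranks below carbon in the CIP order, so boronate 19 carries the same labels as the target (R on ring A, S on ring B).

Step 1
Reactants: 1 3-bromo-4,5-dihydroxybenzaldehyde
Product: 2 3-bromo-4,5-bis(methoxymethoxy)benzaldehyde
Conditions: MOMCl, iPr2NEt, CH2Cl2, 0 °C → rt
Reagents that add atoms: chloromethyl methyl ether (MOMCl), COCCl
Why: Williamson-type O-alkylation of both catechol hydroxyls by the reactive α-chloro ether under amine base masks them as acetals that should tolerate Grignard, organolithium, copper and basic iodine chemistry.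

Step 2
Reactants: 2 3-bromo-4,5-bis(methoxymethoxy)benzaldehyde
Product: 3 racemic 1-[3-bromo-4,5-bis(methoxymethoxy)phenyl]ethan-1-ol
Conditions: MeMgBr, THF, 0 °C; aq. NH4Cl
Reagents that add atoms: methylmagnesium bromide, C[Mg]Br
Why: Grignard addition to the aldehyde is far faster at 0 °C than magnesium–bromine exchange at the aryl bromide, and the carbinol centre formed here is racemic on purpose because the next step removes it.

Step 3
Reactants: 3 racemic 1-[3-bromo-4,5-bis(methoxymethoxy)phenyl]ethan-1-ol
Product: 4 1-[3-bromo-4,5-bis(methoxymethoxy)phenyl]ethan-1-one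
Conditions: Dess–Martin periodinane, CH2Cl2, rt
Reagents that add atoms: none
Why: Dess–Martin oxidation of a secondary benzylic alcohol to the aryl methyl ketone runs under near-neutral conditions that should leave the MOM acetals and the aryl bromide untouched.

Step 4
Reactants: 4 1-[3-bromo-4,5-bis(methoxymethoxy)phenyl]ethan-1-one
Product: 5 (R)-1-[3-bromo-4,5-bis(methoxymethoxy)phenyl]ethan-1-ol
Conditions: RuCl(p-cymene)[(R,R)-TsDPEN] (1 mol %), HCO2H/Et3N (5:2), 30 °C
Reagents that add atoms: none
Why: Noyori–Ikariya asymmetric transfer hydrogenation of an aryl methyl ketone, in which the (R,R)-ligand delivers hydride to the Si face through the six-membered metal–ligand bifunctional transition state (aryl held by a CH/π contact with the cymene ligand), should set the R carbinol.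

Step 5
Reactants: 6 1-(3-bromo-2-hydroxyphenyl)ethan-1-one (3'-bromo-2'-hydroxyacetophenone)
Product: 7 1-[3-bromo-2-(methoxymethoxy)phenyl]ethan-1-one
Conditions: NaH (1.1 equiv), MOMCl, DMF, 0 °C → rt
Reagents that add atoms: chloromethyl methyl ether (MOMCl), COCCl
Why: Williamson-type alkylation of the sodium phenoxide with the α-chloro ether; full deprotonation with NaH overcomes the hydrogen bond to the ortho acetyl group, and one equivalent of base leaves the methyl ketone un-enolised.

Step 6
Reactants: 7 1-[3-bromo-2-(methoxymethoxy)phenyl]ethan-1-one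
Product: 8 (S)-1-[3-bromo-2-(methoxymethoxy)phenyl]ethan-1-ol
Conditions: RuCl(p-cymene)[(S,S)-TsDPEN] (1 mol %), HCO2H/Et3N (5:2), 30 °C
Reagents that add atoms: none
Why: Noyori–Ikariya asymmetric transfer hydrogenation with the mirror-image ligand delivers hydride to the Re face of the aryl methyl ketone and should set the S carbinol, the ortho MOM ether leaving the aryl-versus-methyl discrimination intact.

Step 7
Reactants: 8 (S)-1-[3-bromo-2-(methoxymethoxy)phenyl]ethan-1-ol
Product: 10 (S)-1-[3-hydroxy-2-(methoxymethoxy)phenyl]ethan-1-ol, via aryl pinacol boronate 9 (not isolated)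
Conditions: B2pin2, Pd(dppf)Cl2 (3 mol %), KOAc, 1,4-dioxane, 90 °C; then 30% H2O2, aq. NaOH, THF, 0 °C
Reagents that add atoms: hydrogen peroxide, OO (phenol oxygen); bis(pinacolato)diboron, CC1(C)OB(OC1(C)C)B1OC(C)(C)C(C)(C)O1 (pinacolboryl group of 9 only)
Why: Miyaura borylation of the aryl bromide under weak acetate base, followed in the same flask by peroxide oxidation of the aryl C–B bond (aryl shift from boron to oxygen), should give the phenol without exposing the free secondary alcohol to hot hydroxide and an aryl palladium species that could oxidise it; the carbinol centre is not involved.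

Step 8
Reactants: 5 (R)-1-[3-bromo-4,5-bis(methoxymethoxy)phenyl]ethan-1-ol; 10 (S)-1-[3-hydroxy-2-(methoxymethoxy)phenyl]ethan-1-ol
Product: 11 (R)-1-[3-{3-[(S)-1-hydroxyethyl]-2-(methoxymethoxy)phenoxy}-4,5-bis(methoxymethoxy)phenyl]ethan-1-ol
Conditions: CuI (10 mol %), picolinic acid (20 mol %), K3PO4, DMSO, 90 °C
Reagents that add atoms: none
Why: Ullmann diaryl ether coupling with a copper picolinate catalyst suited to ortho-substituted partners; only the phenol is acidic enough for K3PO4, so arylation should occur at the phenoxide and not at either secondary alcohol, and neither carbinol centre is touched.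

Step 9
Reactants: 11 diaryl ether (R,S)-diol
Product: 12 (R)-1-[3-{3-[(S)-1-(N,N-diisopropylcarbamoyloxy)ethyl]-2-(methoxymethoxy)phenoxy}-4,5-bis(methoxymethoxy)phenyl]ethyl N,N-diisopropylcarbamate
Conditions: iPr2NCOCl, Et3N, CH2Cl2, reflux
Reagents that add atoms: N,N-diisopropylcarbamoyl chloride, CC(C)N(C(C)C)C(=O)Cl
Why: O-carbamoylation of both secondary alcohols by acyl substitution installs the directing and leaving groups for lithiation–borylation; the reaction takes place at oxygen, so the R and S carbinol carbons are unchanged.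

Step 10
Reactants: 13 geraniol
Product: 14 geranyl pinacol boronate, 2-[(2E)-3,7-dimethylocta-2,6-dien-1-yl]-4,4,5,5-tetramethyl-1,3,2-dioxaborolane
Conditions: B2pin2, Pd(MeCN)4(BF4)2 (5 mol %), p-TsOH (5 mol %), DMSO/MeOH, 50 °C
Reagents that add atoms: bis(pinacolato)diboron, CC1(C)OB(OC1(C)C)B1OC(C)(C)C(C)(C)O1
Why: Palladium-catalysed allylic borylation, in which the activated allylic alcohol forms an η3-geranyl palladium intermediate that takes a boryl group at the unhindered primary terminus, should give the linear allyl boronate with the E alkene kept.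

Step 11
Reactants: 14 geranyl pinacol boronate
Product: 16 (E)-homogeranyl pinacol boronate, via chloromethyl boronate complex 15 (not isolated)
Conditions: BrCH2Cl, n-BuLi, THF, −78 °C → rt
Reagents that add atoms: bromochloromethane, ClCBr (the inserted CH2); n-butyllithium, CCCC[Li] (lithium counter-ion of 15 only)
Why: Matteson homologation, in which chloromethyllithium made in situ adds to boron to give complex 15 and the geranyl CH2 then migrates from boron to carbon with loss of chloride, inserts one CH2 by a 1,2-shift without allylic transposition, so the E alkene is unchanged.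

Step 12
Reactants: 12 diaryl ether bis(N,N-diisopropylcarbamate); 16 (E)-homogeranyl pinacol boronate (2.6 equiv)
Product: 19 bis(tertiary benzylic pinacol boronate), via dilithiated bis-carbamate 17 (not isolated), via dilithium bis(boronate) complex 18 (not isolated)
Conditions: s-BuLi (2.5 equiv), Et2O, −78 °C; 16, −78 °C; MgBr2/MeOH, −78 °C → rt
Reagents that add atoms: sec-butyllithium, CCC(C)[Li] (lithium of 17 and counter-ions of 18 only)
Why: s-BuLi removes both carbamate-activated benzylic hydrogens with retention to give the carbonyl-chelated dilithio species 17, each C–Li bond captures one molecule of 16 with retention to give the bis(boronate) complex 18, and on warming with MgBr2/MeOH each homogeranyl CH2 migrates from boron to carbon antiperiplanar to the departing carbamate (1,2-metallate rearrangement, inversion at carbon). The closest known reaction type is the lithiation–borylation of enantioenriched secondary benzylic carbamates with primary alkyl pinacol boronates to tertiary boronates, used here at two such sites of one molecule; no ring is closed. Each new fully substituted centre is controlled only by the configuration of its own carbinol carbon: retention, retention and inversion put the chain where hydrogen was and boron where oxygen was, which should give R at the ring A carbon and S at the ring B carbon. The step needs benzylic instead of ring lithiation and a migration that outruns reversal of the boronate complex. The carbamate carbonyl directs the base to the benzylic C–H at −78 °C in Et2O without a diamine, whereas the only ring hydrogen ortho to a MOM ether (C6–H of ring A, next to the C5 MOM ether) is far less acidic; MgBr2/MeOH speeds the shift and quenches any lithiated carbamate released by reversal, which matters for the para-oxygenated ring A and the ortho-substituted ring B. The two sites lie on different rings and should react independently, and the isolated trisubstituted alkenes of 16 are inert to the base.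

Step 13
Reactants: 19 bis(tertiary benzylic pinacol boronate)
Product: 22 tris-MOM ether of the target, via bis(vinyl boronate) complex 20 (not isolated), via bis(iodoalkyl boronate) 21 (not isolated)
Conditions: CH2=CHMgBr (excess), THF, rt; I2, MeOH, −78 °C; NaOMe, MeOH, −78 °C → rt
Reagents that add atoms: vinylmagnesium bromide, C=C[Mg]Br (both vinyl groups); iodine, II (iodine atoms of 21 only)
Why: Zweifel olefination, in which vinylmagnesium bromide adds to each boron to give complex 20, iodine triggers migration of each tertiary benzylic carbon from boron to the vinyl α-carbon with retention at the migrating carbon, and methoxide-induced anti elimination of boron and iodide from 21 releases each vinyl group, should keep both quaternary centres (R on ring A, S on ring B), the electron-rich boronate complexes reacting with iodine at −78 °C far faster than the isolated chain alkenes.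

Step 14
Reactants: 22 tris-MOM ether of the target
Product: 23 target CNP0325484.1
Conditions: conc. HCl (cat.), MeOH/THF, degassed, rt
Reagents that add atoms: none
Why: Acid-catalysed acetal exchange with methanol should remove the three aryl MOM ethers as dimethoxymethane at room temperature, where the trisubstituted and terminal alkenes are not protonated productively and the quaternary centres, which carry no leaving group or acidic hydrogen, cannot epimerise; degassed solvent protects the catechol from air.

Compound list
1 | 3-bromo-4,5-dihydroxybenzaldehyde | O=Cc1cc(O)c(O)c(Br)c1 | starting material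
2 | 3-bromo-4,5-bis(methoxymethoxy)benzaldehyde | O=Cc1cc(Br)c(OCOC)c(OCOC)c1 | intermediate
3 | racemic 1-[3-bromo-4,5-bis(methoxymethoxy)phenyl]ethan-1-ol | CC(O)c1cc(Br)c(OCOC)c(OCOC)c1 | intermediate
4 | 1-[3-bromo-4,5-bis(methoxymethoxy)phenyl]ethan-1-one | CC(=O)c1cc(Br)c(OCOC)c(OCOC)c1 | intermediate
5 | (R)-1-[3-bromo-4,5-bis(methoxymethoxy)phenyl]ethan-1-ol | C[C@@H](O)c1cc(Br)c(OCOC)c(OCOC)c1 | intermediate
6 | 1-(3-bromo-2-hydroxyphenyl)ethan-1-one | CC(=O)c1cccc(Br)c1O | starting material
7 | 1-[3-bromo-2-(methoxymethoxy)phenyl]ethan-1-one | CC(=O)c1cccc(Br)c1OCOC | intermediate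
8 | (S)-1-[3-bromo-2-(methoxymethoxy)phenyl]ethan-1-ol | C[C@H](O)c1cccc(Br)c1OCOC | intermediate
9 | (S)-1-[2-(methoxymethoxy)-3-(4,4,5,5-tetramethyl-1,3,2-dioxaborolan-2-yl)phenyl]ethan-1-ol | C[C@H](O)c1cccc(B2OC(C)(C)C(C)(C)O2)c1OCOC | intermediate
10 | (S)-1-[3-hydroxy-2-(methoxymethoxy)phenyl]ethan-1-ol | C[C@H](O)c1cccc(O)c1OCOC | intermediate
11 | diaryl ether (R,S)-diol, (R)-1-[3-{3-[(S)-1-hydroxyethyl]-2-(methoxymethoxy)phenoxy}-4,5-bis(methoxymethoxy)phenyl]ethan-1-ol | C[C@@H](O)c1cc(Oc2cccc([C@H](C)O)c2OCOC)c(OCOC)c(OCOC)c1 | intermediate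
12 | bis(N,N-diisopropylcarbamate) of 11 (R at the ring A carbinol carbon, S at the ring B carbinol carbon) | C[C@@H](OC(=O)N(C(C)C)C(C)C)c1cc(Oc2cccc([C@H](C)OC(=O)N(C(C)C)C(C)C)c2OCOC)c(OCOC)c(OCOC)c1 | intermediate
13 | geraniol, (2E)-3,7-dimethylocta-2,6-dien-1-ol | CC(C)=CCC/C(C)=C/CO | starting material
14 | geranyl pinacol boronate | CC(C)=CCC/C(C)=C/CB1OC(C)(C)C(C)(C)O1 | intermediate
15 | lithium (chloromethyl)(geranyl) pinacol boronate complex | [Li+].CC(C)=CCC/C(C)=C/C[B-]1(CCl)OC(C)(C)C(C)(C)O1 | intermediate
16 | (E)-homogeranyl pinacol boronate, 2-[(3E)-4,8-dimethylnona-3,7-dien-1-yl]-4,4,5,5-tetramethyl-1,3,2-dioxaborolane | CC(C)=CCC/C(C)=C/CCB1OC(C)(C)C(C)(C)O1 | intermediate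
17 | doubly α-lithiated 12 (lithium in place of each benzylic hydrogen, configuration retained) | C[C@@]([Li])(OC(=O)N(C(C)C)C(C)C)c1cc(Oc2cccc([C@]([Li])(C)OC(=O)N(C(C)C)C(C)C)c2OCOC)c(OCOC)c(OCOC)c1 | intermediate
18 | dilithium bis(boronate) complex (each benzylic carbon bonded to a tetracoordinate boron bearing pinacol and one homogeranyl group, carbamates still in place) | [Li+].[Li+].C[C@@]([B-]1(CC/C=C(\C)CCC=C(C)C)OC(C)(C)C(C)(C)O1)(OC(=O)N(C(C)C)C(C)C)c1cc(Oc2cccc([C@]([B-]3(CC/C=C(\C)CCC=C(C)C)OC(C)(C)C(C)(C)O3)(C)OC(=O)N(C(C)C)C(C)C)c2OCOC)c(OCOC)c(OCOC)c1 | intermediate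
19 | bis(tertiary benzylic pinacol boronate), each benzylic carbon bearing CH3, homogeranyl, Bpin and aryl (R on ring A, S on ring B) | C[C@@](CC/C=C(\C)CCC=C(C)C)(B1OC(C)(C)C(C)(C)O1)c1cc(Oc2cccc([C@](CC/C=C(\C)CCC=C(C)C)(C)B3OC(C)(C)C(C)(C)O3)c2OCOC)c(OCOC)c(OCOC)c1 | intermediate
20 | bis(vinyl boronate) complex of 19 with bromomagnesium counter-ions | [Mg+2].[Mg+2].[Br-].[Br-].C[C@@](CC/C=C(\C)CCC=C(C)C)([B-]1(C=C)OC(C)(C)C(C)(C)O1)c1cc(Oc2cccc([C@](CC/C=C(\C)CCC=C(C)C)(C)[B-]3(C=C)OC(C)(C)C(C)(C)O3)c2OCOC)c(OCOC)c(OCOC)c1 | intermediate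
21 | bis(β-iodoalkyl pinacol boronate), each quaternary carbon bearing CH(Bpin)CH2I (configuration at CH(Bpin) not controlled) | C[C@@](CC/C=C(\C)CCC=C(C)C)(C(CI)B1OC(C)(C)C(C)(C)O1)c1cc(Oc2cccc([C@](CC/C=C(\C)CCC=C(C)C)(C)C(CI)B3OC(C)(C)C(C)(C)O3)c2OCOC)c(OCOC)c(OCOC)c1 | intermediate
22 | tris-MOM ether of the target (R quaternary carbon on ring A, S on ring B) | C=C[C@@](C)(CC/C=C(\C)CCC=C(C)C)c1cc(OCOC)c(OCOC)c(Oc2cccc([C@](C)(C=C)CC/C=C(\C)CCC=C(C)C)c2OCOC)c1 | intermediate
23 | CNP0325484.1 | C=C[C@@](C)(CC/C=C(\C)CCC=C(C)C)c1cc(O)c(O)c(Oc2cccc([C@](C)(C=C)CC/C=C(\C)CCC=C(C)C)c2O)c1 | target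

Total step count: 14 (steps 1–4 for the ring A piece, 5–7 for the ring B piece, 10–11 for the boronate, 8, 9, 12, 13 and 14 after convergence).
Longest linear sequence: 9 steps (1, 2, 3, 4, 8, 9, 12, 13, 14) from 1.

Steps most likely to fail

Step 12. The second deprotonation may stay incomplete, or one boronate complex (most probably the crowded one on ring B) may revert before its 1,2-shift. Either would leave partly homologated material and erode the configuration of one centre. The fallback builds the two centres one after the other; it sets out from 5 and comes back at 22. Carbamoylation of 5 (iPr2NCOCl, Et3N) would give the (R)-bromo carbamate F1. Ullmann coupling of F1 with 10 under the conditions of step 8 would give the diaryl ether mono-carbamate with a free ring B carbinol F2, and TBSCl/imidazole its silyl ether F3. A single lithiation–borylation of F3 with 16 (s-BuLi, Et2O, −78 °C, then MgBr2/MeOH) would give the ring A tertiary boronate F4, and Zweifel vinylation the ring A vinyl silyl ether F5. TBAF would free the ring B vinyl carbinol F6, carbamoylation would give the ring B vinyl carbamate F7, a second lithiation–borylation with 16 would give the ring B tertiary boronate F8, and a second Zweifel vinylation would deliver 22.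

Step 13. The vinyl nucleophile may fail to add completely to the two crowded tertiary boron atoms, above all the one on ring B next to the ortho MOM ether, or iodine may be consumed by the chain alkenes; partial vinylation or protodeboronation would result. The fallback replaces the boron-to-vinyl exchange by one-carbon homologation and olefination; it sets out from 19 and comes back at 22. Matteson homologation of 19 with chloromethyllithium (BrCH2Cl, n-BuLi, −78 °C → rt, retention at the migrating carbon) would give the bis(boronate) with a CH2 inserted at each centre F9. Basic peroxide would give the neopentyl-type diol F10, Dess–Martin oxidation the non-enolisable dialdehyde F11, and Wittig methylenation (Ph3PCH3Br, KOtBu, THF) would give 22.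

Step 8. Carbon–oxygen bond formation at the electron-rich, ortho-substituted C–Br bond may be sluggish, with hydrodebromination taking over. The fallback changes the coupling to an oxidative Chan–Lam etherification at room temperature; it sets out from 5 and comes back at 11. Miyaura borylation of 5 (B2pin2, Pd(dppf)Cl2, KOAc, dioxane, 90 °C) would give the ring A aryl pinacol boronate F12, periodate cleavage of the pinacol (NaIO4, NH4OAc, acetone/H2O) the ring A arylboronic acid F13, and coupling of F13 with phenol 10 (Cu(OAc)2, pyridine, 4 Å sieves, air, CH2Cl2, rt) would give 11.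

Further compounds
F1 | step 12 | (R)-1-[3-bromo-4,5-bis(methoxymethoxy)phenyl]ethyl N,N-diisopropylcarbamate | C[C@@H](OC(=O)N(C(C)C)C(C)C)c1cc(Br)c(OCOC)c(OCOC)c1
F2 | step 12 | diaryl ether with (R)-carbamate on ring A and free (S)-carbinol on ring B | C[C@@H](OC(=O)N(C(C)C)C(C)C)c1cc(Oc2cccc([C@H](C)O)c2OCOC)c(OCOC)c(OCOC)c1
F3 | step 12 | TBS ether of F2 | C[C@@H](OC(=O)N(C(C)C)C(C)C)c1cc(Oc2cccc([C@H](C)O[Si](C)(C)C(C)(C)C)c2OCOC)c(OCOC)c(OCOC)c1
F4 | step 12 | ring A tertiary pinacol boronate with ring B silyl ether | C[C@@](CC/C=C(\C)CCC=C(C)C)(B1OC(C)(C)C(C)(C)O1)c1cc(Oc2cccc([C@H](C)O[Si](C)(C)C(C)(C)C)c2OCOC)c(OCOC)c(OCOC)c1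
F5 | step 12 | ring A vinyl quaternary compound with ring B silyl ether | C=C[C@@](C)(CC/C=C(\C)CCC=C(C)C)c1cc(OCOC)c(OCOC)c(Oc2cccc([C@H](C)O[Si](C)(C)C(C)(C)C)c2OCOC)c1
F6 | step 12 | ring A vinyl quaternary compound with free ring B (S)-carbinol | C=C[C@@](C)(CC/C=C(\C)CCC=C(C)C)c1cc(OCOC)c(OCOC)c(Oc2cccc([C@H](C)O)c2OCOC)c1
F7 | step 12 | ring A vinyl quaternary compound with ring B (S)-carbamate | C=C[C@@](C)(CC/C=C(\C)CCC=C(C)C)c1cc(OCOC)c(OCOC)c(Oc2cccc([C@H](C)OC(=O)N(C(C)C)C(C)C)c2OCOC)c1
F8 | step 12 | ring A vinyl quaternary compound with ring B tertiary pinacol boronate | C=C[C@@](C)(CC/C=C(\C)CCC=C(C)C)c1cc(OCOC)c(OCOC)c(Oc2cccc([C@](CC/C=C(\C)CCC=C(C)C)(C)B3OC(C)(C)C(C)(C)O3)c2OCOC)c1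
F9 | step 13 | bis(homologated pinacol boronate), CH2Bpin on each quaternary carbon | C[C@@](CC/C=C(\C)CCC=C(C)C)(CB1OC(C)(C)C(C)(C)O1)c1cc(Oc2cccc([C@](CC/C=C(\C)CCC=C(C)C)(C)CB3OC(C)(C)C(C)(C)O3)c2OCOC)c(OCOC)c(OCOC)c1
F10 | step 13 | diol, CH2OH on each quaternary carbon | C[C@@](CC/C=C(\C)CCC=C(C)C)(CO)c1cc(Oc2cccc([C@](CC/C=C(\C)CCC=C(C)C)(C)CO)c2OCOC)c(OCOC)c(OCOC)c1
F11 | step 13 | dialdehyde, CHO on each quaternary carbon | C[C@@](CC/C=C(\C)CCC=C(C)C)(C=O)c1cc(Oc2cccc([C@](CC/C=C(\C)CCC=C(C)C)(C)C=O)c2OCOC)c(OCOC)c(OCOC)c1
F12 | step 8 | (R)-1-[3,4-bis(methoxymethoxy)-5-(4,4,5,5-tetramethyl-1,3,2-dioxaborolan-2-yl)phenyl]ethan-1-ol | C[C@@H](O)c1cc(B2OC(C)(C)C(C)(C)O2)c(OCOC)c(OCOC)c1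
F13 | step 8 | {5-[(R)-1-hydroxyethyl]-2,3-bis(methoxymethoxy)phenyl}boronic acid | C[C@@H](O)c1cc(B(O)O)c(OCOC)c(OCOC)c1
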